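The time of reading is 30 h in alpha and 10 h in theta, and the two times cannot be compared until each is turned into a count of turnovers.

| flask | starting material | remark | time |
|---|---|---|---|
| maple | 0.064 M | run made earlier |  |
| cedar | 0.43 M | run made earlier |  |
| alpha | 0.12 M |  | 30 h |
| theta | 0.50 M |  | 10 h |

* the flask that ends with the higher amount of target, in percent of the starting material charged, or "neither" when 2 percentage points or less lies between them (alpha / theta / neither)
* final target, as a percentage of the starting material charged, in alpha
* final target, as a percentage of the starting material charged, in theta

- percent here means starting material units held: one target counts as two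

| run | time / h | target / % | starting material / % |
|---|---|---|---|
| maple | 0.333 | 1.7 | 97.4 |
| maple | 1.00 | 6.4 | 94.5 |
| maple | 2.00 | 10.9 | 88.8 |
| maple | 2.50 | 14.0 | 86.4 |
| maple | 4.00 | 19.6 | 79.8 |
| maple | 5.00 | 24.4 | 76.6 |
| cedar | 0.417 | 14.7 | 84.6 |
| cedar | 0.667 | 23.0 | 77.9 |
| cedar | 1.00 | 29.5 | 70.7 |
| cedar | 2.00 | 45.7 | 54.5 |
| cedar | 3.00 | 56.5 | 44.5 |
| cedar | 5.00 | 67.2 | 31.8 |

(standard deviation of a reading: 0.5 percentage points)

In both runs the two columns add up to about the whole charge, with one target counted as two starting material, so no third species shows in the balance. The last row of each run is the one to read, with f as the fraction of the charge left. The turnover count is N = 1/f − 1, the time measured in first half-lives, so f = 1/(1 + N).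

Maple's last row, 76.6% left at 5.00 h, gives N = 0.305. Cedar's last row, 31.8% left at the same time, gives 2.14. The count therefore grows with the charge, as second-order kinetics requires. Dividing by concentration and time gives 0.955 M⁻¹ h⁻¹ for maple and 0.998 M⁻¹ h⁻¹ for cedar, which agree within the scatter. Their mean is K = 0.976 M⁻¹ h⁻¹, the turnovers per unit of concentration and time.

My own reckoning gives alpha N = 3.51, leaving 22.2% and so 77.8% target. Theta gets N = 4.88, leaving 17.0% and so 83.0% target. Both reckoned ends lie beyond cedar's last reading, so the late readings are the ones to watch.

The forecast says 77.7% for alpha and 82.9% for theta, names theta, and warns that “any late reversal would lower these figures somewhat”.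

The flask gives 77.9% in alpha and 83.1% in theta, so theta ends higher.

    2 starting material → target (k = 0.490 M⁻¹ h⁻¹)

Theta stops short of the whole charge mainly through the time allowed: read at 100 h instead, it holds 98.0% as target against 83.1%, which covers 88% of what is missing. Charge and time meet in the count, 4.88 for theta against 3.51 for alpha. The order turns in the neighbour of alpha charged with 0.48 M: its count is 14.1, 6.62% stays as starting material, and its target reaches 93.4%, above theta's 83.1%.

The readings are simulated for an exercise; scatter was added.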